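Ring A (C1–C5, C10) is closed last, by forming C3–C4 on an intact ring B taken from (R)-carvone. The key step exploits the 1,3-relationship between the C2 oxygen and the gem-dimethyl carbon C4 next to ring-fusion carbon C5: carvone's isopropenyl group is C4 with its methyls, and a 2-chloroallyl arm on quaternary C10 is C1–C3. Acid turns the isopropenyl group into the C4 cation; the chloroalkene traps it, closing ring A and unmasking the C2 ketone in one operation (Lansbury annulation). The carvone carbonyl carbon becomes C9 and carries a citronellyl-derived side chain; the (Z)-coumarate is attached last.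

Key step: step 6

Remark: labdane numbering is used throughout, also for the ring B precursors (ring A = C1–C5, C10; ring B = C5–C10; side chain C11–C15; C16 on C13, C17 on C8, C18/C19 on C4, C20 on C10); α is the face opposite C20.

Step 1
Reactants: 1 (R)-(−)-carvone
Product: 3 (5R)-6-methylcarvone (C6 epimers), via lithium dienolate 2 (not isolated)
Conditions: LiN(iPr)2, THF, −78 °C; MeI, −78 → 0 °C
Reagents that add atoms: iodomethane, CI
Why: Kinetic α′-deprotonation of the enone and C-methylation of the cross-conjugated enolate (enolate alkylation) should install C20; the new centre is re-enolised in step 2, so its configuration does not matter.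

Step 2
Reactants: 3 (5R)-6-methylcarvone
Product: 5 6-(2-chloroallyl)-6-methylcarvone (chloroallyl trans to isopropenyl), via lithium enolate 4 (not isolated)
Conditions: LiN(iPr)2, THF, −78 °C; 2,3-dichloroprop-1-ene, DMPU, Bu4NI (cat.), −78 → 23 °C
Reagents that add atoms: 2,3-dichloroprop-1-ene, ClCC(Cl)=C
Why: Enolate alkylation with an allylic chloride should occur on the face anti to the adjacent C5 isopropenyl group, setting quaternary C10 with the C1–C3 arm trans to isopropenyl and C20 cis to it.

Step 3
Reactants: 6 (R)-citronellyl bromide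
Product: 8 (S)-5-bromo-3-methylpent-1-ene, via methoxy hydroperoxide 7 (not isolated)
Conditions: O3, CH2Cl2/MeOH, −78 °C; then Cu(OAc)2·H2O, FeSO4·7H2O, −20 → 23 °C
Reagents that add atoms: none
Why: Criegee ozonolysis in methanol should give the α-methoxy hydroperoxide at the former CH carbon, which divalent iron cleaves to an alkoxy radical that loses methyl formate by β-scission, and divalent copper oxidises the primary radical to the terminal alkene without touching the C13 stereocentre.

Step 4
Reactants: 8 (S)-5-bromo-3-methylpent-1-ene; 5 6-(2-chloroallyl)-6-methylcarvone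
Product: 10 tertiary allylic alcohol at C9 (C9 epimers), via Grignard reagent 9 (not isolated)
Conditions: Mg, THF, 23 → 45 °C; then CeCl3, 5, THF, −78 → 0 °C; aqueous NH4Cl work-up
Reagents that add atoms: none
Why: Cerium-promoted Grignard 1,2-addition should deliver the side chain to the hindered, non-enolisable enone carbonyl without deprotonation or conjugate addition; the carbinol configuration is irrelevant because C9 becomes sp2 in step 5.

Step 5
Reactants: 10 tertiary allylic alcohol
Product: 11 transposed enone (C7 ketone, C8=C9, side chain on C9)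
Conditions: pyridinium chlorochromate (C5H5NH)[CrO3Cl], CH2Cl2, 4 Å sieves, 23 °C
Reagents that add atoms: pyridinium chlorochromate, [O-][Cr](=O)(=O)Cl.c1cc[nH+]cc1
Why: Dauben–Babler oxidative transposition: the tertiary allylic chromate ester should undergo [3,3] shift to C7 and be oxidised there, leaving the chloroalkene and both terminal alkenes untouched.

Step 6
Reactants: 11 transposed enone
Product: 12 (5S,10S,13S)-labda-8,14-diene-2,7-dione
Conditions: HCO2H (98%), 23 → 45 °C
Reagents that add atoms: formic acid, O=CO
Why: Markovnikov protonation of the 1,1-disubstituted isopropenyl alkene should give the tertiary C4 cation, which is attacked through a chair-like six-membered transition state by the CH2 terminus (C3) of the 2-chloroallyl arm on C10; the chlorine-stabilised C2 cation is captured by formic acid and collapses to the C2 ketone with loss of HCl and CO. The closest known reaction type is the Lansbury chloro-olefin annulation, a cation–olefin cyclization terminated by a vinyl chloride as masked ketone. Ring A is closed in the 6-endo-trig mode with respect to the chloroalkene, forming C3–C4 and turning the former =CH2 carbon into the second C4 methyl. No stereocentre is created (C4 becomes gem-dimethyl, C2 a carbonyl); the trans ring fusion follows from the C5 and C10 configurations fixed by carvone and step 2, since only the conformer with the C4 and C1 arms trans-diequatorial on ring B can close. The step needs protonation of the isopropenyl group in preference to the side-chain vinyl group, the chloroalkene and the deactivated enone (secured by the higher basicity of a 1,1-disubstituted alkene), attack by the unsubstituted alkene carbon (secured by chlorine stabilisation of the C2 cation), and closure faster than 1,2-hydride shift from C5 (secured by the pre-organised six-atom array).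

Step 7
Reactants: 12 labda-8,14-diene-2,7-dione
Product: 14 (13S)-2α,7-bis(trimethylsilyloxy)labda-7,14-diene (9α-H), via dilithium enolate alkoxide 13 (not isolated)
Conditions: Li, NH3(l), THF, t-BuOH (3 equiv), −78 → −33 °C; isoprene; NH3 removed; Me3SiCl, Et3N, THF, −78 → 0 °C
Reagents that add atoms: chlorotrimethylsilane, C[Si](C)(C)Cl
Why: Dissolving-metal reduction should convert the enone into the regiodefined C7–C8 enolate with axial (α) protonation at C9 in the locked trans-decalin (side chain equatorial, β) and reduce the C2 ketone under thermodynamic control to the equatorial 2α-alkoxide (the axial site faces the syn-axial C4 and C10 methyls); silylation traps both oxygens (reductive enolate trapping).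

Step 8
Reactants: 14 bis(trimethylsilyl) compound
Product: 16 (13S)-2α-(trimethylsilyloxy)labda-7,14-dien-7-yl triflate, via lithium enolate 15 (not isolated)
Conditions: MeLi, THF, 0 → 23 °C; then PhNTf2, −78 → 0 °C
Reagents that add atoms: N-phenylbis(trifluoromethanesulfonimide), O=S(=O)(N(c1ccccc1)S(=O)(=O)C(F)(F)F)C(F)(F)F
Why: Methyllithium should cleave only the silyl enol ether, regenerating the regiodefined lithium enolate for O-triflation, while the alkyl silyl ether at C2 is inert.

Step 9
Reactants: 16 enol triflate
Product: 18 (2S,5S,9S,10S,13S)-labda-7,14-dien-2-ol, via trimethylsilyl ether 17 (not isolated)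
Conditions: Pd(OAc)2 (5 mol %), PPh3, Bu3N, HCO2H, DMF, 60 °C; then K2CO3, MeOH, 23 °C
Reagents that add atoms: none
Why: Palladium-catalysed formate reduction of the enol triflate (oxidative addition to zerovalent palladium, formate decarboxylation, C–H reductive elimination) should fix the alkene at C7=C8, and methanolysis removes the labile silyl ether.

Step 10
Reactants: 18 labda-7,14-dien-2α-ol
Product: 20 (2S,5S,9S,10S,13S)-labd-7-ene-2,15-diol, via alkylborane 19 (not isolated)
Conditions: 9-BBN (2.5 equiv), THF, 0 → 23 °C; then NaOH, H2O2, 0 → 23 °C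
Reagents that add atoms: hydrogen peroxide, OO
Why: Anti-Markovnikov hydroboration with 9-BBN should take only the monosubstituted C14=C15 alkene and leave the trisubstituted ring alkene, and oxidation gives the primary C15 alcohol.

Step 11
Reactants: 21 4-(tert-butyldimethylsilyloxy)benzaldehyde
Product: 22 methyl (Z)-3-[4-(tert-butyldimethylsilyloxy)phenyl]prop-2-enoate
Conditions: methyl bis(2,2,2-trifluoroethyl)phosphonoacetate, KN(SiMe3)2, 18-crown-6, THF, −78 °C
Reagents that add atoms: methyl 2-[bis(2,2,2-trifluoroethoxy)phosphoryl]acetate, COC(=O)CP(=O)(OCC(F)(F)F)OCC(F)(F)F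
Why: Still–Gennari olefination with the electron-poor phosphonate under dissociating conditions should give the kinetic (Z)-enoate.

Step 12
Reactants: 22 methyl (Z)-silyloxycinnamate
Product: 23 (Z)-4-hydroxycinnamic acid ((Z)-p-coumaric acid)
Conditions: LiOH, THF/MeOH/H2O, 23 °C, dark; 1 M HCl work-up
Reagents that add atoms: lithium hydroxide, [Li+].[OH-]
Why: Saponification should cleave the methyl ester and the aryl silyl ether together, and the (Z)-alkene is stable to base at room temperature in the dark.

Step 13
Reactants: 20 labd-7-ene-2α,15-diol; 23 (Z)-p-coumaric acid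
Product: 24 (2S,5S,9S,10S,13S)-2-hydroxylabd-7-en-15-yl (2Z)-3-(4-hydroxyphenyl)prop-2-enoate
Conditions: PPh3, DIAD, THF, 0 → 23 °C, dark
Reagents that add atoms: none
Why: Mitsunobu esterification should activate only the primary C15 alcohol (the 2α-alcohol is hindered), the carboxylate outcompetes the far less acidic phenol, and the absence of acyl activation preserves the (Z)-geometry.

Compound list
1 | (R)-(−)-carvone | CC1=CC[C@@H](C(C)=C)CC1=O | starting material
2 | lithium dienolate of carvone (not isolated) | [Li+].CC1=CC[C@@H](C(C)=C)C=C1[O-] | intermediate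
3 | (5R)-2,6-dimethyl-5-(prop-1-en-2-yl)cyclohex-2-en-1-one, C6 epimers (6-methylcarvone) | CC1=CC[C@@H](C(C)=C)C(C)C1=O | intermediate
4 | lithium enolate of 6-methylcarvone (not isolated) | [Li+].CC1=CC[C@@H](C(C)=C)C(C)=C1[O-] | intermediate
5 | (5S,6S)-6-(2-chloroprop-2-en-1-yl)-2,6-dimethyl-5-(prop-1-en-2-yl)cyclohex-2-en-1-one | CC1=CC[C@@H](C(C)=C)[C@](C)(CC(Cl)=C)C1=O | intermediate
6 | (R)-citronellyl bromide, (6R)-8-bromo-2,6-dimethyloct-2-ene | C[C@H](CCC=C(C)C)CCBr | starting material
7 | (4R)-6-bromo-1-methoxy-4-methylhexyl hydroperoxide (not isolated) | C[C@H](CCC(OC)OO)CCBr | intermediate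
8 | (S)-5-bromo-3-methylpent-1-ene | C[C@H](C=C)CCBr | intermediate
9 | [(3S)-3-methylpent-4-en-1-yl]magnesium bromide (not isolated) | C[C@H](C=C)CC[Mg]Br | intermediate
10 | (5S,6S)-6-(2-chloroprop-2-en-1-yl)-2,6-dimethyl-1-[(3S)-3-methylpent-4-en-1-yl]-5-(prop-1-en-2-yl)cyclohex-2-en-1-ol, C1 epimers | CC1=CC[C@@H](C(C)=C)[C@](C)(CC(Cl)=C)C1(O)CC[C@H](C)C=C | intermediate
11 | (4S,5S)-4-(2-chloroprop-2-en-1-yl)-2,4-dimethyl-3-[(3S)-3-methylpent-4-en-1-yl]-5-(prop-1-en-2-yl)cyclohex-2-en-1-one | O=C1C[C@@H](C(C)=C)[C@](C)(CC(Cl)=C)C(CC[C@H](C)C=C)=C1C | intermediate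
12 | (5S,10S,13S)-labda-8,14-diene-2,7-dione (trans-fused, 5α-H, 10β-CH3) | O=C1C[C@H]2C(C)(C)CC(=O)C[C@]2(C)C(CC[C@H](C)C=C)=C1C | intermediate
13 | dilithium C7 enolate / C2α alkoxide of the reduced dione (not isolated) | [Li+].[Li+].CC1=C([O-])C[C@H]2C(C)(C)C[C@H]([O-])C[C@]2(C)[C@H]1CC[C@H](C)C=C | intermediate
14 | (5S,9R,10S,13S)-2α,7-bis(trimethylsilyloxy)labda-7,14-diene | CC1=C(O[Si](C)(C)C)C[C@H]2C(C)(C)C[C@H](O[Si](C)(C)C)C[C@]2(C)[C@H]1CC[C@H](C)C=C | intermediate
15 | lithium C7 enolate, 2α-trimethylsilyl ether (not isolated) | [Li+].CC1=C([O-])C[C@H]2C(C)(C)C[C@H](O[Si](C)(C)C)C[C@]2(C)[C@H]1CC[C@H](C)C=C | intermediate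
16 | (5S,9R,10S,13S)-2α-(trimethylsilyloxy)labda-7,14-dien-7-yl trifluoromethanesulfonate | CC1=C(OS(=O)(=O)C(F)(F)F)C[C@H]2C(C)(C)C[C@H](O[Si](C)(C)C)C[C@]2(C)[C@H]1CC[C@H](C)C=C | intermediate
17 | (5S,9S,10S,13S)-2α-(trimethylsilyloxy)labda-7,14-diene (not isolated) | CC1=CC[C@H]2C(C)(C)C[C@H](O[Si](C)(C)C)C[C@]2(C)[C@H]1CC[C@H](C)C=C | intermediate
18 | (2S,5S,9S,10S,13S)-labda-7,14-dien-2-ol (2α-OH) | CC1=CC[C@H]2C(C)(C)C[C@H](O)C[C@]2(C)[C@H]1CC[C@H](C)C=C | intermediate
19 | B-[(13R)-2α-hydroxylabd-7-en-15-yl]-9-borabicyclo[3.3.1]nonane (not isolated) | CC1=CC[C@H]2C(C)(C)C[C@H](O)C[C@]2(C)[C@H]1CC[C@H](C)CCB1C2CCCC1CCC2 | intermediate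
20 | (2S,5S,9S,10S,13S)-labd-7-ene-2,15-diol | CC1=CC[C@H]2C(C)(C)C[C@H](O)C[C@]2(C)[C@H]1CC[C@H](C)CCO | intermediate
21 | 4-(tert-butyldimethylsilyloxy)benzaldehyde | O=Cc1ccc(O[Si](C)(C)C(C)(C)C)cc1 | starting material
22 | methyl (Z)-3-[4-(tert-butyldimethylsilyloxy)phenyl]prop-2-enoate | COC(=O)/C=C\c1ccc(O[Si](C)(C)C(C)(C)C)cc1 | intermediate
23 | (Z)-3-(4-hydroxyphenyl)prop-2-enoic acid | OC(=O)/C=C\c1ccc(O)cc1 | intermediate
24 | (2S,5S,9S,10S,13S)-2-hydroxylabd-7-en-15-yl (2Z)-3-(4-hydroxyphenyl)prop-2-enoate | CC1=CC[C@H]2C(C)(C)C[C@H](O)C[C@]2(C)[C@H]1CC[C@H](C)CCOC(=O)/C=C\c1ccc(O)cc1 | target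

Total steps: 13. Longest linear sequence: 10 steps (1, 2, 4–10, 13).

Steps most likely to fail

Step 6. The C4 cation may be drained by 1,2-hydride shift from C5 and proton loss into conjugation with the enone, or sit as the tertiary formate, before the weakly nucleophilic chloroalkene closes the ring; slow addition of formic acid to the side-chain vinyl group would add to the loss. The fallback sets out from 3 and returns at 12; it closes ring A earlier with a much stronger π-nucleophile and no side chain present. Enolate 4 is alkylated with methyl (E)-4-bromo-3-methoxybut-2-enoate to give the enol ether F1, and aqueous HCl gives the β-keto ester F2. SnCl4 in CH2Cl2 should then close ring A through C3–C4 by attack of the tin-bound β-keto ester enol on the C4 cation, giving the bicyclic β-keto ester F3. LiCl in wet DMSO at 150 °C (Krapcho) gives the enedione F4, and ethylene glycol with PPTS masks the unconjugated C2 ketone as the dioxolane F5. Grignard reagent 9 with CeCl3 gives the carbinol F6, pyridinium chlorochromate gives the transposed enone F7, and aqueous HCl in THF removes the dioxolane to give 12.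

Step 7. The enolate may be protonated and reduced further, the C2 ketone may be reduced incompletely or couple to a pinacol, and the enolate regiochemistry may scramble by proton exchange during silylation. The fallback sets out from 12 and returns at 18; it separates the two reductions. Ketalisation of the C2 ketone gives the dioxolane F7 (the compound met in the previous fallback). Li/NH3 with one equivalent of t-BuOH followed directly by PhNTf2 gives the enol triflate F8, and Pd(OAc)2/PPh3/Bu3N/HCO2H gives the alkene ketal F9. Aqueous HCl gives labda-7,14-dien-2-one F10, and sodium in isopropanol/toluene (thermodynamic reduction to the equatorial alcohol) gives 18.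

Step 3. The primary ozonide may fragment in the other sense, putting the carbonyl oxide on the acetone fragment, so that the chain ends as an aldehyde and no radical fragmentation follows. The fallback sets out from 6 and returns at 8. Ozonolysis with Me2S work-up gives (R)-6-bromo-4-methylhexanal F11, which is dehydroformylated to 8 by rhodium-catalysed transfer hydroformylation onto norbornadiene ([Rh(cod)(OMe)]2, Xantphos, 3-methoxybenzoic acid, THF, 60 °C).

Further compounds
F1 | step 6 | 6-methylcarvone bearing at C10 (trans to isopropenyl) an (E)-2-methoxy-4-methoxy-4-oxobut-2-en-1-yl group | CC1=CC[C@@H](C(C)=C)[C@](C)(C/C(OC)=C\C(=O)OC)C1=O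
F2 | step 6 | 6-methylcarvone bearing at C10 (trans to isopropenyl) a 4-methoxy-2,4-dioxobutyl group (β-keto ester) | CC1=CC[C@@H](C(C)=C)[C@](C)(CC(=O)CC(=O)OC)C1=O
F3 | step 6 | trans-fused bicyclic β-keto ester: ring A closed, CO2Me on C3, C2 ketone, C9 ketone conjugated with C7=C8 (5α-H, 10β-CH3, C3 epimers) | CC1=CC[C@H]2C(C)(C)C(C(=O)OC)C(=O)C[C@]2(C)C1=O
F4 | step 6 | trans-fused bicyclic enedione: C2 ketone, C9 ketone, C7=C8 (5α-H, 10β-CH3) | CC1=CC[C@H]2C(C)(C)CC(=O)C[C@]2(C)C1=O
F5 | step 6 | C2 ethylene ketal of the bicyclic enedione | CC1=CC[C@H]2C(C)(C)CC3(OCCO3)C[C@]2(C)C1=O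
F6 | step 6 | C9 tertiary carbinol from addition of the side chain to the ketal (C9 epimers) | CC1=CC[C@H]2C(C)(C)CC3(OCCO3)C[C@]2(C)C1(O)CC[C@H](C)C=C
F7 | step 6 | C2 ethylene ketal of (5S,10S,13S)-labda-8,14-diene-2,7-dione | O=C1C[C@H]2C(C)(C)CC3(OCCO3)C[C@]2(C)C(CC[C@H](C)C=C)=C1C
F8 | step 7 | C2 ethylene ketal of (13S)-2-oxolabda-7,14-dien-7-yl trifluoromethanesulfonate (9α-H) | CC1=C(OS(=O)(=O)C(F)(F)F)C[C@H]2C(C)(C)CC3(OCCO3)C[C@]2(C)[C@H]1CC[C@H](C)C=C
F9 | step 7 | (5S,9S,10S,13S)-labda-7,14-dien-2-one ethylene ketal | CC1=CC[C@H]2C(C)(C)CC3(OCCO3)C[C@]2(C)[C@H]1CC[C@H](C)C=C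
F10 | step 7 | (5S,9S,10S,13S)-labda-7,14-dien-2-one | CC1=CC[C@H]2C(C)(C)CC(=O)C[C@]2(C)[C@H]1CC[C@H](C)C=C
F11 | step 3 | (R)-6-bromo-4-methylhexanal | C[C@H](CCC=O)CCBr
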